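**Plan**

Retrosynthesis: the three benzyl groups come off first. Ring A is then cut at C1–C2 and C5–C6 (retro-[4+2]), next the acyl–oxygen bond of the resulting but-2-ynoate, and last the B–C depside ester bond.
Enabling feature: ring A is hexasubstituted (C1 ester carbonyl, C2 OH, C3 H, C4 OH, C5 OAc, C6 CH3). Its C1–C6 edge is the triple bond of a but-2-ynoate of the ring B phenol, and C2–C3–C4–C5 with its three oxygens is methyl 4-acetoxyacetoacetate in bis(silyl) dienol form.
Forward: rings B and C both come ready-made from orsellinic acid through one common protected ester and are joined first. The ring B phenol is then freed and acylated with but-2-ynoic acid, and ring A, the only ring built, is made last by cycloaddition and loss of methanol.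
The acetyl group arrives on the diene, so O5 is distinguished from O2 and O4 from the outset, and the crowded A–B ester exists before ring A does.
Stereochemistry: the target has no stereocentre and no stereogenic double bond, and the two sp3 carbons of the cycloadduct vanish on aromatisation.

Key step: step 11

Assumption: the double-bond geometries of the enol silane and the diene, and the relative configuration of the cycloadduct, are drawn as expected from allylic strain and suprafacial addition. All are erased on aromatisation, and only the outward (3Z) placement of the acetoxy group matters for reactivity.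

Step 1
Reactants: 1 orsellinic acid (2,4-dihydroxy-6-methylbenzoic acid)
Product: 2 benzyl 2,4-dihydroxy-6-methylbenzoate
Conditions: BnBr (1.05 equiv), KHCO3 (1.1 equiv), DMF, rt
Reagents that add atoms: benzyl bromide, BrCc1ccccc1
Why: Carboxylate alkylation (SN2 on benzyl bromide): KHCO3 ionises only the carboxylic acid, so both phenols stay free, and room temperature keeps this easily decarboxylated acid intact.

Step 2
Reactants: 2 benzyl 2,4-dihydroxy-6-methylbenzoate
Product: 3 benzyl 2-hydroxy-4-(methoxymethoxy)-6-methylbenzoate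
Conditions: MOMCl (1.1 equiv), i-Pr2NEt (1.5 equiv), CH2Cl2, 0 °C to rt
Reagents that add atoms: chloromethyl methyl ether, COCCl
Why: Regioselective O-alkylation with an alpha-chloro ether: the C2 hydroxyl is hydrogen-bonded to the ester carbonyl and less acidic, so one equivalent of reagent goes to the C4 hydroxyl, as is routine for 2,4-dihydroxybenzoates.

Step 3
Reactants: 3 benzyl 2-hydroxy-4-(methoxymethoxy)-6-methylbenzoate
Product: 4 benzyl 2-(benzyloxy)-4-(methoxymethoxy)-6-methylbenzoate
Conditions: BnBr (1.5 equiv), K2CO3 (2 equiv), DMF, 60 °C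
Reagents that add atoms: benzyl bromide, BrCc1ccccc1
Why: Williamson ether synthesis: carbonate in warm DMF breaks the chelate and the only remaining phenoxide is benzylated, while the MOM acetal and the flanked benzyl ester are inert to these conditions.

Step 4
Reactants: 4 benzyl 2-(benzyloxy)-4-(methoxymethoxy)-6-methylbenzoate
Product: 5 benzyl 2-(benzyloxy)-4-hydroxy-6-methylbenzoate
Conditions: 3 M aq HCl, THF, 45 °C
Reagents that add atoms: none
Why: Acid-catalysed acetal hydrolysis: the aryl MOM ether ionises far more readily than benzyl ethers or the shielded benzyl ester react, so only the C4 phenol of the future ring C is freed.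

Step 5
Reactants: 4 benzyl 2-(benzyloxy)-4-(methoxymethoxy)-6-methylbenzoate
Product: 6 2-(benzyloxy)-4-(methoxymethoxy)-6-methylbenzoic acid
Conditions: KOH (10 equiv), DMSO/H2O 4:1, 90 °C; then 1 M HCl to pH 3–4, 0 °C
Reagents that add atoms: potassium hydroxide, [K+].[OH-]
Why: Saponification by acyl–oxygen cleavage of a doubly ortho-substituted benzoate needs poorly solvated hydroxide in aqueous DMSO, conditions customary for orsellinate esters and harmless to MOM and benzyl ethers, and the cold, mild acidification spares the acetal.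

Step 6
Reactants: 5 benzyl 2-(benzyloxy)-4-hydroxy-6-methylbenzoate; 6 2-(benzyloxy)-4-(methoxymethoxy)-6-methylbenzoic acid
Product: 7 benzyl 2-(benzyloxy)-4-{[2-(benzyloxy)-4-(methoxymethoxy)-6-methylbenzoyl]oxy}-6-methylbenzoate
Conditions: DCC (1.2 equiv), DMAP (0.2 equiv), CH2Cl2, 0 °C to rt
Reagents that add atoms: none
Why: Steglich esterification: DMAP carries the acyl group from the O-acylisourea to the single free phenol, the usual way to form depside bonds from fully O-protected 6-alkyl-2,4-dioxygenated benzoic acids.

Step 7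
Reactants: 7 benzyl 2-(benzyloxy)-4-{[2-(benzyloxy)-4-(methoxymethoxy)-6-methylbenzoyl]oxy}-6-methylbenzoate
Product: 8 benzyl 2-(benzyloxy)-4-{[2-(benzyloxy)-4-hydroxy-6-methylbenzoyl]oxy}-6-methylbenzoate
Conditions: 3 M aq HCl, THF, 45 °C
Reagents that add atoms: none
Why: Acid-catalysed acetal hydrolysis as in step 4; the diaryl ester is screened by its two ortho substituents and withstands dilute acid, so only the ring B phenol is unmasked.

Step 8
Reactants: 8 benzyl 2-(benzyloxy)-4-{[2-(benzyloxy)-4-hydroxy-6-methylbenzoyl]oxy}-6-methylbenzoate; 9 but-2-ynoic acid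
Product: 10 benzyl 2-(benzyloxy)-4-{[2-(benzyloxy)-4-(but-2-ynoyloxy)-6-methylbenzoyl]oxy}-6-methylbenzoate
Conditions: DCC (1.2 equiv), DMAP (0.05 equiv), CH2Cl2, 0 °C to rt
Reagents that add atoms: none
Why: Steglich esterification is a routine preparation of aryl but-2-ynoates, and the low DMAP loading and low temperature limit conjugate addition of the catalyst to the ynoate.

Step 9
Reactants: 11 methyl 4-chloroacetoacetate
Product: 12 methyl 4-acetoxy-3-oxobutanoate
Conditions: KOAc (1.5 equiv), AcOH (2 equiv), DMF, rt
Reagents that add atoms: potassium acetate, CC(=O)[O-].[K+]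
Why: SN2 displacement of a primary alpha-keto chloride by acetate; the acetic acid buffer keeps the beta-keto ester un-ionised, so self-alkylation and closure to a tetronate are held back.

Step 10
Reactants: 12 methyl 4-acetoxy-3-oxobutanoate
Product: 14 (1Z,3Z)-4-acetoxy-1-methoxy-1,3-bis(trimethylsilyloxy)buta-1,3-diene, via mono enol silane 13 (not isolated)
Conditions: Me3SiOTf (2.2 equiv), Et3N (3 equiv), Et2O, 0 °C to rt; pentane extraction under argon, used crude
Reagents that add atoms: trimethylsilyl trifluoromethanesulfonate, C[Si](C)(C)OS(=O)(=O)C(F)(F)F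
Why: Double soft enolisation with silyl triflate and a tertiary amine is a known one-flask route from beta-keto esters to 1-alkoxy-1,3-bis(silyloxy)dienes: the enol is silylated first, silylation of the ester carbonyl then acidifies the C4 protons (already activated by the acetoxy group) for vinylogous deprotonation, and allylic strain places the acetoxy group trans to C2.

Step 11
Reactants: 10 benzyl 2-(benzyloxy)-4-{[2-(benzyloxy)-4-(but-2-ynoyloxy)-6-methylbenzoyl]oxy}-6-methylbenzoate; 14 (1Z,3Z)-4-acetoxy-1-methoxy-1,3-bis(trimethylsilyloxy)buta-1,3-diene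
Product: 17 benzyl 4-{[4-({3-acetoxy-4,6-dihydroxy-2-methylbenzoyl}oxy)-2-(benzyloxy)-6-methylbenzoyl]oxy}-2-(benzyloxy)-6-methylbenzoate, via cycloadduct 15 (not isolated), via bis(trimethylsilyl) ether 16 (not isolated)
Conditions: 14 (3 equiv, in portions), PhMe, 120 °C, sealed tube; then 1 M aq HCl, THF, 0 °C
Reagents that add atoms: none
Why: Electron-rich diene 14 and electron-poor ynoate 10 should combine in a normal-demand, strongly asynchronous Diels–Alder reaction in which the bond from the acetoxy-bearing diene terminus to the methyl-bearing alkyne carbon (ring A C5–C6) runs ahead of the bond from the ketene acetal carbon to the ester-bearing alkyne carbon (C1–C2), the limiting case being a Mukaiyama–Michael addition followed by ring closure. The closest known reaction type is the cycloaddition–aromatisation of 1-alkoxy-1,3-bis(silyloxy)buta-1,3-dienes with 3-alkylpropiolates to give 6-alkyl-2,4-dihydroxybenzoates, and the 4-acetoxy group on the diene is a variation within that class that has yet to be tried. Ring A closes as a six-membered carbocycle in an intermolecular [4+2] mode, both new sigma bonds arising in one operation, to give cyclohexa-1,4-diene 15. In 15 the mixed ketal carbon C2 and the doubly allylic C5–H face each other across the ring, so methanol leaves by 1,4-elimination with aromatisation as driving force to give 16, the C5–O bond cannot be lost because C2 carries no hydrogen, and cold dilute acid then removes the two aryl silyl ethers without touching the aryl acetate. No stereocentre is retained, since C2 and C5 of 15 both become sp2. The step needs one orientation and one reacting site: the oxygen donors at diene C1 and C3 reinforce each other and put the largest HOMO coefficient on C4, the acetoxy oxygen (cross-conjugated with its own carbonyl) is too weak a donor to reverse this, the ynoate LUMO is largest at the beta carbon and is lowered by the electron-poor aryl ester, the (3Z) geometry keeps the acetoxy group outside the s-cis diene, and benzylation of rings B and C leaves no acidic proton to quench the ketene acetal.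

Step 12
Reactants: 17 benzyl 4-{[4-({3-acetoxy-4,6-dihydroxy-2-methylbenzoyl}oxy)-2-(benzyloxy)-6-methylbenzoyl]oxy}-2-(benzyloxy)-6-methylbenzoate
Product: 18 4-{[4-({3-acetoxy-4,6-dihydroxy-2-methylbenzoyl}oxy)-2-hydroxy-6-methylbenzoyl]oxy}-2-hydroxy-6-methylbenzoic acid (CNP0154030.0)
Conditions: H2 (1 atm), 10% Pd/C, EtOAc, rt
Reagents that add atoms: none
Why: Catalytic hydrogenolysis of two aryl benzyl ethers and one benzyl ester is the standard end-game for depsides, and neutral, non-nucleophilic EtOAc avoids solvolysis of the aryl esters and drift of the acetyl group from O5 to the neighbouring O4.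

**Compound list**

1 | orsellinic acid (2,4-dihydroxy-6-methylbenzoic acid) | Cc1cc(O)cc(O)c1C(=O)O | starting material
2 | benzyl 2,4-dihydroxy-6-methylbenzoate | Cc1cc(O)cc(O)c1C(=O)OCc1ccccc1 | intermediate
3 | benzyl 2-hydroxy-4-(methoxymethoxy)-6-methylbenzoate | COCOc1cc(C)c(C(=O)OCc2ccccc2)c(O)c1 | intermediate
4 | benzyl 2-(benzyloxy)-4-(methoxymethoxy)-6-methylbenzoate | COCOc1cc(C)c(C(=O)OCc2ccccc2)c(OCc2ccccc2)c1 | intermediate
5 | benzyl 2-(benzyloxy)-4-hydroxy-6-methylbenzoate (ring C phenol) | Cc1cc(O)cc(OCc2ccccc2)c1C(=O)OCc1ccccc1 | intermediate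
6 | 2-(benzyloxy)-4-(methoxymethoxy)-6-methylbenzoic acid (ring B acid) | COCOc1cc(C)c(C(=O)O)c(OCc2ccccc2)c1 | intermediate
7 | benzyl 2-(benzyloxy)-4-{[2-(benzyloxy)-4-(methoxymethoxy)-6-methylbenzoyl]oxy}-6-methylbenzoate | COCOc1cc(C)c(C(=O)Oc2cc(C)c(C(=O)OCc3ccccc3)c(OCc3ccccc3)c2)c(OCc2ccccc2)c1 | intermediate
8 | benzyl 2-(benzyloxy)-4-{[2-(benzyloxy)-4-hydroxy-6-methylbenzoyl]oxy}-6-methylbenzoate (ring B–C phenol) | Oc1cc(C)c(C(=O)Oc2cc(C)c(C(=O)OCc3ccccc3)c(OCc3ccccc3)c2)c(OCc2ccccc2)c1 | intermediate
9 | but-2-ynoic acid | CC#CC(=O)O | starting material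
10 | benzyl 2-(benzyloxy)-4-{[2-(benzyloxy)-4-(but-2-ynoyloxy)-6-methylbenzoyl]oxy}-6-methylbenzoate (ynoate) | CC#CC(=O)Oc1cc(C)c(C(=O)Oc2cc(C)c(C(=O)OCc3ccccc3)c(OCc3ccccc3)c2)c(OCc2ccccc2)c1 | intermediate
11 | methyl 4-chloroacetoacetate | COC(=O)CC(=O)CCl | starting material
12 | methyl 4-acetoxy-3-oxobutanoate | COC(=O)CC(=O)COC(C)=O | intermediate
13 | methyl (Z)-4-acetoxy-3-(trimethylsilyloxy)but-2-enoate (mono enol silane) | COC(=O)/C=C(/COC(C)=O)O[Si](C)(C)C | intermediate
14 | (1Z,3Z)-4-acetoxy-1-methoxy-1,3-bis(trimethylsilyloxy)buta-1,3-diene | CO/C(O[Si](C)(C)C)=C/C(O[Si](C)(C)C)=C/OC(C)=O | intermediate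
15 | racemic cyclohexa-1,4-diene cycloadduct: ring A with C2(OMe)(OSiMe3), C3H=C4(OSiMe3), C5H(OAc), C6(CH3)=C1(CO2Ar); OMe and OAc cis; one enantiomer drawn | CO[C@]1(O[Si](C)(C)C)C=C(O[Si](C)(C)C)[C@H](OC(C)=O)C(C)=C1C(=O)Oc1cc(C)c(C(=O)Oc2cc(C)c(C(=O)OCc3ccccc3)c(OCc3ccccc3)c2)c(OCc2ccccc2)c1 | intermediate
16 | ring A 2,4-bis(trimethylsilyl) ether of 17 | CC(=O)Oc1c(O[Si](C)(C)C)cc(O[Si](C)(C)C)c(C(=O)Oc2cc(C)c(C(=O)Oc3cc(C)c(C(=O)OCc4ccccc4)c(OCc4ccccc4)c3)c(OCc3ccccc3)c2)c1C | intermediate
17 | benzyl 4-{[4-({3-acetoxy-4,6-dihydroxy-2-methylbenzoyl}oxy)-2-(benzyloxy)-6-methylbenzoyl]oxy}-2-(benzyloxy)-6-methylbenzoate | CC(=O)Oc1c(O)cc(O)c(C(=O)Oc2cc(C)c(C(=O)Oc3cc(C)c(C(=O)OCc4ccccc4)c(OCc4ccccc4)c3)c(OCc3ccccc3)c2)c1C | intermediate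
18 | 4-{[4-({3-acetoxy-4,6-dihydroxy-2-methylbenzoyl}oxy)-2-hydroxy-6-methylbenzoyl]oxy}-2-hydroxy-6-methylbenzoic acid (CNP0154030.0) | CC(=O)Oc1c(O)cc(O)c(C(=O)Oc2cc(C)c(C(=O)Oc3cc(C)c(C(=O)O)c(O)c3)c(O)c2)c1C | target

**Totals and risks**

Total step count: 12.
Longest linear sequence: 9 steps (1, 2, 3, 5, 6, 7, 8, 11, 12).

**Steps most likely to fail**

**Step 11.** Both bond-forming termini are substituted: the diene carbon carries the acetoxy group and the alkyne carbon carries the methyl group. Ring formation may therefore be slower than thermal decay of the ketene acetal, protodesilylation, or silyl/acetyl exchange across the enediol unit.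

The fallback gives up the cycloaddition, sets out from 8 and comes back at 18.
- Purchased 2,4-dihydroxy-6-methylbenzaldehyde F1 is dibenzylated (BnBr, K2CO3, DMF) to 2,4-bis(benzyloxy)-6-methylbenzaldehyde F2.
- Baeyer–Villiger oxidation (mCPBA, CH2Cl2) gives 2,4-bis(benzyloxy)-6-methylphenyl formate F3.
- Methanolysis (catalytic K2CO3, MeOH) converts it to 2,4-bis(benzyloxy)-6-methylphenol F4, which is acetylated at once (Ac2O, pyridine) to 2,4-bis(benzyloxy)-6-methylphenyl acetate F5.
- Vilsmeier–Haack formylation (POCl3, DMF) should attack the carbon between the methyl group and a benzyloxy group, para to the other benzyloxy group, as 3,5-dialkoxytoluenes do. This gives 3-acetoxy-4,6-bis(benzyloxy)-2-methylbenzaldehyde F6.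
- Pinnick oxidation (NaClO2, NaH2PO4, 2-methylbut-2-ene, t-BuOH/H2O) gives 3-acetoxy-4,6-bis(benzyloxy)-2-methylbenzoic acid F7.
- The acid is joined to 8 through its mixed trifluoroacetic anhydride ((CF3CO)2O, PhMe, rt), the classical answer to crowded depside bonds, to give the pentabenzyl tridepside F8.
- Hydrogenolysis under the conditions of step 12 then gives 18.

**Step 10.** The second enolisation may stall at the mono enol silane. The silyl triflate may also attack C2 or the acetate, or the diene may be lost by hydrolysis on isolation.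

The fallback sets out from 12 and comes back at 14.
- The two enolisations are separated and the second changes mechanism.
- 12 is converted with Me3SiCl/Et3N into 13, which is now isolated by distillation.
- The C4 proton is then removed kinetically with LiN(SiMe3)2 in THF at −78 °C with Me3SiCl present from the start. A lithium dienolate is thus trapped on oxygen before acyl transfer can set in, in place of the amine/silyl triflate route.
- No compound outside the list arises, hence the entry F0.

**Step 5.** Hydroxide attack at the doubly flanked carbonyl may be so slow that forcing conditions erode the ether protecting groups. The MOM acetal may also be lost, or the electron-rich acid may decarboxylate, during acidification.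

The fallback sets out from 1 and comes back at 6.
- The ring B acid gets its own ester, cleavable without acyl attack.
- Allyl bromide/KHCO3/DMF gives allyl 2,4-dihydroxy-6-methylbenzoate F9.
- MOMCl/i-Pr2NEt gives allyl 2-hydroxy-4-(methoxymethoxy)-6-methylbenzoate F10.
- BnBr/K2CO3/DMF gives allyl 2-(benzyloxy)-4-(methoxymethoxy)-6-methylbenzoate F11.
- Tsuji–Trost deallylation (catalytic Pd(PPh3)4, morpholine, THF, rt) releases 6 under neutral conditions.
- Compound 4 then serves only as the source of 5.

**Further compounds**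

F1 | step 11 | 2,4-dihydroxy-6-methylbenzaldehyde (purchased) | Cc1cc(O)cc(O)c1C=O
F2 | step 11 | 2,4-bis(benzyloxy)-6-methylbenzaldehyde | Cc1cc(OCc2ccccc2)cc(OCc2ccccc2)c1C=O
F3 | step 11 | 2,4-bis(benzyloxy)-6-methylphenyl formate | Cc1cc(OCc2ccccc2)cc(OCc2ccccc2)c1OC=O
F4 | step 11 | 2,4-bis(benzyloxy)-6-methylphenol | Cc1cc(OCc2ccccc2)cc(OCc2ccccc2)c1O
F5 | step 11 | 2,4-bis(benzyloxy)-6-methylphenyl acetate | CC(=O)Oc1c(C)cc(OCc2ccccc2)cc1OCc1ccccc1
F6 | step 11 | 3-acetoxy-4,6-bis(benzyloxy)-2-methylbenzaldehyde | CC(=O)Oc1c(C)c(C=O)c(OCc2ccccc2)cc1OCc1ccccc1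
F7 | step 11 | 3-acetoxy-4,6-bis(benzyloxy)-2-methylbenzoic acid | CC(=O)Oc1c(C)c(C(=O)O)c(OCc2ccccc2)cc1OCc1ccccc1
F8 | step 11 | pentabenzyl tridepside (ring A 2,4-di-O-benzyl ether of 17) | CC(=O)Oc1c(OCc2ccccc2)cc(OCc2ccccc2)c(C(=O)Oc2cc(C)c(C(=O)Oc3cc(C)c(C(=O)OCc4ccccc4)c(OCc4ccccc4)c3)c(OCc3ccccc3)c2)c1C
F0 | step 10 | none | none
F9 | step 5 | allyl 2,4-dihydroxy-6-methylbenzoate | C=CCOC(=O)c1c(C)cc(O)cc1O
F10 | step 5 | allyl 2-hydroxy-4-(methoxymethoxy)-6-methylbenzoate | C=CCOC(=O)c1c(C)cc(OCOC)cc1O
F11 | step 5 | allyl 2-(benzyloxy)-4-(methoxymethoxy)-6-methylbenzoate | C=CCOC(=O)c1c(C)cc(OCOC)cc1OCc1ccccc1
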